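The route rests on cutting the C3–C4 bond of the 3,7-dimethyldeca-2,6-dienyl chain: the sp2–sp3 bond inside the 1,5-diene C2=C3–C4–C5–C6=C7, where the methyl-bearing Z-vinyl carbon of the allylic ester meets a homoallylic CH2. A one-pot zinc insertion/Negishi alkyl–alkenyl coupling joins both fully elaborated halves with retention of all alkene geometries. Its precursors are a homoallylic iodide that already carries the (E)-alkylidene, silyl-protected hydroxybutyrolactone ring (stereocentres from 2-deoxy-D-ribose) and the (Z)-3-iodobut-2-enyl ester of (E)-3-methylpent-2-enoic acid, whose geometry is fixed by hydroxyl-directed trans-hydroalumination. Only a desilylation follows.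

Key step: step 15

Remark on the chemistry: (2E)-3-methylpent-2-enoic acid is taken as a commercial, geometrically pure starting material. The target is read as the trans-(4S,5R) lactone with a 2Z,6E chain, an (E)-alkylidene and an (E)-enoate.

Step 1
Reactants: 1 2-deoxy-D-ribose
Product: 2 2-deoxy-D-ribono-1,4-lactone, (4S,5R)-4-hydroxy-5-(hydroxymethyl)oxolan-2-one
Conditions: Br2, H2O, rt; then concentration
Reagents that add atoms: none
Why: Bromine-water oxidation of the aldose at the anomeric carbon gives the aldonic acid, which should close to the five-membered 1,4-lactone; sugar C3 and C4 are untouched and supply both stereocentres of the target (lactone C4 S, C5 R, trans) from the chiral pool.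

Step 2
Reactants: 2 2-deoxy-D-ribono-1,4-lactone
Product: 3 (4S,5R)-4-[(tert-butyldimethylsilyl)oxy]-5-{[(tert-butyldimethylsilyl)oxy]methyl}oxolan-2-one
Conditions: TBSCl (2.5 equiv), imidazole, DMF, rt
Reagents that add atoms: tert-butyldimethylsilyl chloride, CC(C)(C)[Si](C)(C)Cl
Why: Standard imidazole-mediated silylation of both hydroxyl groups should proceed without touching the lactone.

Step 3
Reactants: 3 bis-TBS lactone
Product: 4 (4S,5R)-4-[(tert-butyldimethylsilyl)oxy]-5-(hydroxymethyl)oxolan-2-one
Conditions: TFA/H2O/THF (1:1:4), 0 °C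
Reagents that add atoms: none
Why: Acid-catalysed hydrolysis of silyl ethers is strongly rate-dependent on steric hindrance, so the primary TBS ether should be cleaved selectively while the ring secondary TBS ether stays.

Step 4
Reactants: 4 primary alcohol
Product: 5 (2S,3S)-3-[(tert-butyldimethylsilyl)oxy]-5-oxooxolane-2-carbaldehyde (same spatial arrangement as 4; the descriptor at the former C5 changes by CIP priority only)
Conditions: Dess–Martin periodinane, CH2Cl2, 0 °C to rt; used crude
Reagents that add atoms: none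
Why: Dess–Martin oxidation works under non-basic conditions, which should avoid epimerisation of the α-oxygenated aldehyde carbon and β-elimination of the silyloxy group.

Step 5
Reactants: 5 aldehyde
Product: 6 (4S,5R)-4-[(tert-butyldimethylsilyl)oxy]-5-(2-methylprop-1-en-1-yl)oxolan-2-one
Conditions: i-PrPPh3I, n-BuLi, THF, 0 °C; then 5, −78 to 0 °C
Reagents that add atoms: isopropyltriphenylphosphonium iodide, CC(C)[P+](c1ccccc1)(c1ccccc1)c1ccccc1.[I-]
Why: Wittig olefination with the non-stabilised isopropylidene ylide should take the aldehyde far faster than the lactone at low temperature; the new alkene carries two identical methyl groups, so no geometry issue arises and C5 is not touched.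

Step 6
Reactants: 7 3-[(tert-butyldimethylsilyl)oxy]propanal
Product: 8 5-[(tert-butyldimethylsilyl)oxy]-2-methylpent-1-en-3-ol (racemic)
Conditions: isopropenylmagnesium bromide, THF, −78 to 0 °C
Reagents that add atoms: isopropenylmagnesium bromide, CC(=C)[Mg]Br
Why: Grignard 1,2-addition to the aldehyde gives the 2-methylallylic alcohol; its carbinol stereocentre is erased in the next step, so the racemate suffices.

Step 7
Reactants: 8 allylic alcohol
Product: 10 ethyl (4E)-7-[(tert-butyldimethylsilyl)oxy]-4-methylhept-4-enoate, via mixed ketene acetal 9 (not isolated)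
Conditions: MeC(OEt)3 (excess), EtCO2H (cat.), 140 °C, EtOH distilled off
Reagents that add atoms: triethyl orthoacetate, CCOC(C)(OCC)OCC
Why: Johnson–Claisen rearrangement through a chair transition state with the CH2CH2OTBS group equatorial should give the (E)-trisubstituted alkene (the later C6=C7 of the chain) with high selectivity.

Step 8
Reactants: 10 ethyl ester
Product: 11 (4E)-7-[(tert-butyldimethylsilyl)oxy]-4-methylhept-4-enal
Conditions: DIBAL-H (1.05 equiv), CH2Cl2, −78 °C; Rochelle salt work-up
Reagents that add atoms: none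
Why: Partial DIBAL reduction at −78 °C stops at the aluminium hemiacetal, which should release the aldehyde on work-up without touching alkene or silyl ether.

Step 9
Reactants: 6 isobutenyl lactone; 11 chain aldehyde
Product: 13 (4S,5R)-4-[(tert-butyldimethylsilyl)oxy]-3-[(4E)-7-[(tert-butyldimethylsilyl)oxy]-1-hydroxy-4-methylhept-4-en-1-yl]-5-(2-methylprop-1-en-1-yl)oxolan-2-one (mixture of epimers at C3 and the carbinol carbon), via lithium enolate 12 (not isolated)
Conditions: LDA (1.1 equiv), THF, −78 °C, 30 min; then 11, −78 °C; AcOH quench at −78 °C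
Reagents that add atoms: none
Why: Aldol addition of the lithium lactone enolate at −78 °C should outpace β-elimination of the ring silyloxy group; both new stereocentres are removed in step 10, so their configuration does not matter.

Step 10
Reactants: 13 aldol adduct
Product: 15 (3E,4S,5R)-4-[(tert-butyldimethylsilyl)oxy]-3-[(4E)-7-[(tert-butyldimethylsilyl)oxy]-4-methylhept-4-en-1-ylidene]-5-(2-methylprop-1-en-1-yl)oxolan-2-one, via mesylate 14 (not isolated)
Conditions: MsCl, Et3N, CH2Cl2, 0 °C; then DBU, 0 °C to rt
Reagents that add atoms: none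
Why: Mesylation followed by E1cB elimination through the lactone enolate should expel the far better exocyclic leaving group (mesylate versus silanolate) and favour the more stable (E)-alkylidene lactone with the chain remote from the carbonyl oxygen; any minor Z isomer would be removed by chromatography.

Step 11
Reactants: 15 bis-silyl alkylidene lactone
Product: 16 (3E,4S,5R)-4-[(tert-butyldimethylsilyl)oxy]-3-[(4E)-7-hydroxy-4-methylhept-4-en-1-ylidene]-5-(2-methylprop-1-en-1-yl)oxolan-2-one
Conditions: CSA (0.1 equiv), MeOH/CH2Cl2 (1:1), 0 °C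
Reagents that add atoms: none
Why: Acid-catalysed methanolysis should cleave the unhindered primary TBS ether selectively, while the secondary ring TBS ether, flanked by the alkylidene and isobutenyl groups, survives.

Step 12
Reactants: 16 primary alcohol
Product: 17 (3E,4S,5R)-4-[(tert-butyldimethylsilyl)oxy]-3-[(4E)-7-iodo-4-methylhept-4-en-1-ylidene]-5-(2-methylprop-1-en-1-yl)oxolan-2-one
Conditions: I2, PPh3, imidazole, CH2Cl2, 0 °C to rt
Reagents that add atoms: iodine, II
Why: Appel-type iodination converts the primary alcohol through its alkoxyphosphonium salt into the homoallylic iodide under neutral conditions that the lactone, silyl ether and alkenes should tolerate.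

Step 13
Reactants: 18 but-2-yn-1-ol
Product: 20 (2Z)-3-iodobut-2-en-1-ol, via cyclic alkenylaluminate 19 (not isolated)
Conditions: Red-Al, THF, 0 °C to rt; EtOAc; then I2, THF, −78 to 0 °C
Reagents that add atoms: iodine, II
Why: Hydroxyl-directed trans-hydroalumination of the propargylic alcohol delivers hydride to C2 and aluminium to C3 in a five-membered oxa-aluminacycle, and iodinolysis of the C–Al bond with retention should give the (Z)-3-iodoalkenol only.

Step 14
Reactants: 20 (2Z)-3-iodobut-2-en-1-ol; 21 (2E)-3-methylpent-2-enoic acid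
Product: 22 (2Z)-3-iodobut-2-en-1-yl (2E)-3-methylpent-2-enoate
Conditions: PPh3, DIAD, THF, 0 °C to rt
Reagents that add atoms: none
Why: Mitsunobu esterification makes the carboxylate the nucleophile towards the primary alkoxyphosphonium salt, so the acid is never turned into an acylating agent and its (E)-enoate should neither deconjugate nor isomerise.

Step 15
Reactants: 17 homoallylic iodide; 22 (Z)-alkenyl iodide ester
Product: 24 (2Z,6E,10E)-10-[(4S,5R)-4-[(tert-butyldimethylsilyl)oxy]-5-(2-methylprop-1-en-1-yl)-2-oxooxolan-3-ylidene]-3,7-dimethyldeca-2,6-dien-1-yl (2E)-3-methylpent-2-enoate, via alkylzinc iodide 23 (not isolated)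
Conditions: Zn dust (activated with BrCH2CH2Br/TMSCl), LiCl, THF, 40 °C; supernatant transferred, then 22, PdCl2(DPEphos) (5 mol%), THF/DMF, rt
Reagents that add atoms: none
Why: Zinc inserts into the primary C–I bond of 17 to give the homoallylic zinc iodide 23, which should tolerate lactone, silyl ether and enoate; Pd(0) then adds oxidatively to the C(sp2)–I bond of 22, and transmetalation from zinc followed by reductive elimination forges the C3–C4 bond. The closest known reaction type is the Negishi homoallyl–alkenyl coupling used to assemble the 1,5-dienes of terpenoids. No ring is closed and no stereocentre is formed; the stereochemical task is retention of the Z geometry at C2=C3 (fixed in 22) and of the E geometries at C6=C7 and at the alkylidene (fixed in 17), which the stereoretentive oxidative addition and reductive elimination and the inertness of the remote alkenes should secure. Chemoselectivity is needed for the alkenyl iodide over the two allylic C–O bonds (the 3,3-disubstituted allylic ester and the lactone C5–O) and over the alkylidene-lactone Michael acceptor; it rests on the much faster oxidative addition of Pd(0) to alkenyl iodides at room temperature and on the inertness of alkylzinc halides towards esters and enoates without copper. The wide-bite-angle DPEphos ligand should speed reductive elimination so that β-hydride elimination from the alkyl–palladium intermediate does not compete.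

Step 16
Reactants: 24 TBS-protected coupling product
Product: 25 (2Z,6E,10E)-10-[(4S,5R)-4-hydroxy-5-(2-methylprop-1-en-1-yl)-2-oxooxolan-3-ylidene]-3,7-dimethyldeca-2,6-dien-1-yl (2E)-3-methylpent-2-enoate (target)
Conditions: HF·pyridine, pyridine, THF, 0 °C to rt
Reagents that add atoms: none
Why: Buffered fluoride desilylation should remove the secondary TBS ether without conjugate addition to the alkylidene lactone, ester cleavage or ionisation of the allylic C–O bonds.

Compound list
1 | 2-deoxy-D-ribose, (3S,4R)-3,4,5-trihydroxypentanal (drawn open-chain) | O=CC[C@H](O)[C@H](O)CO | starting material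
2 | 2-deoxy-D-ribono-1,4-lactone, (4S,5R)-4-hydroxy-5-(hydroxymethyl)oxolan-2-one | O=C1C[C@H](O)[C@@H](CO)O1 | intermediate
3 | (4S,5R)-4-[(tert-butyldimethylsilyl)oxy]-5-{[(tert-butyldimethylsilyl)oxy]methyl}oxolan-2-one | O=C1C[C@H](O[Si](C)(C)C(C)(C)C)[C@@H](CO[Si](C)(C)C(C)(C)C)O1 | intermediate
4 | (4S,5R)-4-[(tert-butyldimethylsilyl)oxy]-5-(hydroxymethyl)oxolan-2-one | O=C1C[C@H](O[Si](C)(C)C(C)(C)C)[C@@H](CO)O1 | intermediate
5 | (2S,3S)-3-[(tert-butyldimethylsilyl)oxy]-5-oxooxolane-2-carbaldehyde | O=C1C[C@H](O[Si](C)(C)C(C)(C)C)[C@@H](C=O)O1 | intermediate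
6 | (4S,5R)-4-[(tert-butyldimethylsilyl)oxy]-5-(2-methylprop-1-en-1-yl)oxolan-2-one | O=C1C[C@H](O[Si](C)(C)C(C)(C)C)[C@@H](C=C(C)C)O1 | intermediate
7 | 3-[(tert-butyldimethylsilyl)oxy]propanal | O=CCCO[Si](C)(C)C(C)(C)C | starting material
8 | 5-[(tert-butyldimethylsilyl)oxy]-2-methylpent-1-en-3-ol (racemic) | C=C(C)C(O)CCO[Si](C)(C)C(C)(C)C | intermediate
9 | mixed ketene acetal, tert-butyl({3-[(1-ethoxyethenyl)oxy]-4-methylpent-4-en-1-yl}oxy)dimethylsilane (not isolated) | C=C(OCC)OC(CCO[Si](C)(C)C(C)(C)C)C(C)=C | intermediate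
10 | ethyl (4E)-7-[(tert-butyldimethylsilyl)oxy]-4-methylhept-4-enoate | CCOC(=O)CC/C(C)=C/CCO[Si](C)(C)C(C)(C)C | intermediate
11 | (4E)-7-[(tert-butyldimethylsilyl)oxy]-4-methylhept-4-enal | O=CCC/C(C)=C/CCO[Si](C)(C)C(C)(C)C | intermediate
12 | lithium enolate of lactone 6 (not isolated) | [Li]OC1=C[C@H](O[Si](C)(C)C(C)(C)C)[C@@H](C=C(C)C)O1 | intermediate
13 | aldol adduct, (4S,5R)-4-[(tert-butyldimethylsilyl)oxy]-3-[(4E)-7-[(tert-butyldimethylsilyl)oxy]-1-hydroxy-4-methylhept-4-en-1-yl]-5-(2-methylprop-1-en-1-yl)oxolan-2-one (epimer mixture at C3 and the carbinol carbon) | OC(CC/C(C)=C/CCO[Si](C)(C)C(C)(C)C)C1C(=O)O[C@H](C=C(C)C)[C@H]1O[Si](C)(C)C(C)(C)C | intermediate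
14 | methanesulfonate of 13 (not isolated) | CS(=O)(=O)OC(CC/C(C)=C/CCO[Si](C)(C)C(C)(C)C)C1C(=O)O[C@H](C=C(C)C)[C@H]1O[Si](C)(C)C(C)(C)C | intermediate
15 | (3E,4S,5R)-4-[(tert-butyldimethylsilyl)oxy]-3-[(4E)-7-[(tert-butyldimethylsilyl)oxy]-4-methylhept-4-en-1-ylidene]-5-(2-methylprop-1-en-1-yl)oxolan-2-one | CC(C)(C)[Si](C)(C)OCC/C=C(\C)CC/C=C1/C(=O)O[C@H](C=C(C)C)[C@H]1O[Si](C)(C)C(C)(C)C | intermediate
16 | (3E,4S,5R)-4-[(tert-butyldimethylsilyl)oxy]-3-[(4E)-7-hydroxy-4-methylhept-4-en-1-ylidene]-5-(2-methylprop-1-en-1-yl)oxolan-2-one | OCC/C=C(\C)CC/C=C1/C(=O)O[C@H](C=C(C)C)[C@H]1O[Si](C)(C)C(C)(C)C | intermediate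
17 | (3E,4S,5R)-4-[(tert-butyldimethylsilyl)oxy]-3-[(4E)-7-iodo-4-methylhept-4-en-1-ylidene]-5-(2-methylprop-1-en-1-yl)oxolan-2-one | ICC/C=C(\C)CC/C=C1/C(=O)O[C@H](C=C(C)C)[C@H]1O[Si](C)(C)C(C)(C)C | intermediate
18 | but-2-yn-1-ol | CC#CCO | starting material
19 | cyclic alkenylaluminate, sodium 2,2-bis(2-methoxyethoxy)-3-methyl-2,5-dihydro-1,2-oxaaluminol-2-uide (not isolated) | CC1=CCO[Al-]1(OCCOC)OCCOC.[Na+] | intermediate
20 | (2Z)-3-iodobut-2-en-1-ol | C/C(I)=C/CO | intermediate
21 | (2E)-3-methylpent-2-enoic acid | CC/C(C)=C/C(=O)O | starting material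
22 | (2Z)-3-iodobut-2-en-1-yl (2E)-3-methylpent-2-enoate | CC/C(C)=C/C(=O)OC/C=C(/C)I | intermediate
23 | alkylzinc iodide from 17, {(3E,7E)-7-[(4S,5R)-4-[(tert-butyldimethylsilyl)oxy]-5-(2-methylprop-1-en-1-yl)-2-oxooxolan-3-ylidene]-4-methylhept-3-en-1-yl}zinc iodide (not isolated) | I[Zn]CC/C=C(\C)CC/C=C1/C(=O)O[C@H](C=C(C)C)[C@H]1O[Si](C)(C)C(C)(C)C | intermediate
24 | (2Z,6E,10E)-10-[(4S,5R)-4-[(tert-butyldimethylsilyl)oxy]-5-(2-methylprop-1-en-1-yl)-2-oxooxolan-3-ylidene]-3,7-dimethyldeca-2,6-dien-1-yl (2E)-3-methylpent-2-enoate | CC/C(C)=C/C(=O)OC/C=C(/C)CC/C=C(\C)CC/C=C1/C(=O)O[C@H](C=C(C)C)[C@H]1O[Si](C)(C)C(C)(C)C | intermediate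
25 | (2Z,6E,10E)-10-[(4S,5R)-4-hydroxy-5-(2-methylprop-1-en-1-yl)-2-oxooxolan-3-ylidene]-3,7-dimethyldeca-2,6-dien-1-yl (2E)-3-methylpent-2-enoate | CC/C(C)=C/C(=O)OC/C=C(/C)CC/C=C(\C)CC/C=C1/C(=O)O[C@H](C=C(C)C)[C@H]1O | target

Total step count: 16. Longest linear sequence: 11 steps (1, 2, 3, 4, 5, 9, 10, 11, 12, 15, 16).

Steps most likely to fail

Step 15. The zinc insertion may stall or the organozinc may be protonated, and Pd(0) may ionise the allylic carboxylate of 22 or 24, diverting the zinc reagent into allylic substitution instead of the alkenyl coupling. The fallback takes the allylic carboxylate out of the palladium step. It sets out from 20 and 17 and comes back to the route at 24. Alcohol 20 would be silylated (TESCl, imidazole, CH2Cl2) to (2Z)-3-iodobut-2-en-1-yl triethylsilyl ether F1. Negishi coupling of F1 with the zinc reagent 23, made from 17 as before, should give the bis-silyl ether (3E,4S,5R)-4-[(tert-butyldimethylsilyl)oxy]-3-[(4E,8Z)-4,8-dimethyl-10-[(triethylsilyl)oxy]deca-4,8-dien-1-ylidene]-5-(2-methylprop-1-en-1-yl)oxolan-2-one F2. Selective methanolysis of the primary allylic TES ether (PPTS, MeOH, 0 °C) would free the allylic alcohol (3E,4S,5R)-4-[(tert-butyldimethylsilyl)oxy]-3-[(4E,8Z)-10-hydroxy-4,8-dimethyldeca-4,8-dien-1-ylidene]-5-(2-methylprop-1-en-1-yl)oxolan-2-one F3. Mitsunobu esterification of F3 with acid 21 (PPh3, DIAD) then gives 24.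

Step 5. The basic ylide may epimerise the α-oxygenated aldehyde carbon, trigger β-elimination of the silyloxy group or attack the lactone carbonyl. The fallback builds the alkene without strong base. It sets out from 5 and comes back at 6. Non-basic Takai–Lombardo methylenation (CH2I2, Zn, TiCl4, THF), which leaves esters untouched, should give (4S,5R)-4-[(tert-butyldimethylsilyl)oxy]-5-ethenyloxolan-2-one F4. Cross-metathesis of F4 with 2-methylbut-2-ene (Grubbs second-generation catalyst, 40 °C) would install the isobutenyl group and give 6.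

Step 10. The E1cB elimination may show poor E/Z control, and loss of the ring silyloxy group may compete. The fallback replaces the aldol–dehydration (steps 9 and 10) by an olefination. It sets out from 6 (with 11) and comes back at 15. C-Phosphorylation of the lactone enolate (LDA 2.2 equiv, ClP(O)(OEt)2, THF, −78 °C, via the vinyl phosphate and 1,3-phosphorus shift) should give diethyl [(4R,5R)-4-[(tert-butyldimethylsilyl)oxy]-5-(2-methylprop-1-en-1-yl)-2-oxooxolan-3-yl]phosphonate F5, which has the same spatial arrangement as 6 and differs in the C4 descriptor by CIP priority only. Horner–Wadsworth–Emmons olefination of F5 with aldehyde 11 under mild Masamune–Roush conditions (LiCl, DBU, MeCN) is expected to favour the (E)-alkylidene lactone 15.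

Further compounds
F1 | step 15 | (2Z)-3-iodobut-2-en-1-yl triethylsilyl ether | CC[Si](CC)(CC)OC/C=C(/C)I
F2 | step 15 | (3E,4S,5R)-4-[(tert-butyldimethylsilyl)oxy]-3-[(4E,8Z)-4,8-dimethyl-10-[(triethylsilyl)oxy]deca-4,8-dien-1-ylidene]-5-(2-methylprop-1-en-1-yl)oxolan-2-one | CC[Si](CC)(CC)OC/C=C(/C)CC/C=C(\C)CC/C=C1/C(=O)O[C@H](C=C(C)C)[C@H]1O[Si](C)(C)C(C)(C)C
F3 | step 15 | (3E,4S,5R)-4-[(tert-butyldimethylsilyl)oxy]-3-[(4E,8Z)-10-hydroxy-4,8-dimethyldeca-4,8-dien-1-ylidene]-5-(2-methylprop-1-en-1-yl)oxolan-2-one | OC/C=C(/C)CC/C=C(\C)CC/C=C1/C(=O)O[C@H](C=C(C)C)[C@H]1O[Si](C)(C)C(C)(C)C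
F4 | step 5 | (4S,5R)-4-[(tert-butyldimethylsilyl)oxy]-5-ethenyloxolan-2-one | O=C1C[C@H](O[Si](C)(C)C(C)(C)C)[C@@H](C=C)O1
F5 | step 10 | diethyl [(4R,5R)-4-[(tert-butyldimethylsilyl)oxy]-5-(2-methylprop-1-en-1-yl)-2-oxooxolan-3-yl]phosphonate (C3 epimer mixture) | CCOP(=O)(OCC)C1C(=O)O[C@H](C=C(C)C)[C@H]1O[Si](C)(C)C(C)(C)C
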